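**Assumption:** the target (C22H26O7) has no stereocentre, so the "single enantiomer" is simply the one achiral constitution drawn; the ring stereocentres of the cyclohexenone intermediates are racemic and are erased on aromatisation.

## Retrosynthetic overview

1. Cut the depside ester C(=O)–OAr: ring A acid 8 (2,4-bis(benzyloxy)-6-pentylbenzoic acid) plus ring B phenol 15 (benzyl 2,4-dihydroxy-6-propylbenzoate). All three benzyl groups come off in one final hydrogenolysis.
2. Each resorcylate ring comes from a methyl 6-alkyl-2-hydroxy-4-oxocyclohex-2-ene-1-carboxylate by bromine-mediated aromatisation.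
3. Each cyclohexenone ester comes from an intermolecular Michael addition of dimethyl malonate to an (E)-alk-3-en-2-one (key C–C bond, the future C1–C6 bond of the arene), followed in the same flask by Claisen (Dieckmann) ring closure.
4. Order of ring formation: ring A (pentyl) is built and aromatised in one branch, ring B (propyl) in a parallel branch; the two are joined by esterification, then deprotected.

## Route

**Step 1**
Reactants: 1 (E)-non-3-en-2-one; 2 dimethyl malonate
Product: 4 methyl 2-hydroxy-4-oxo-6-pentylcyclohex-2-ene-1-carboxylate, via Michael adduct 3 (not isolated)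
Conditions: NaOMe (1.1 equiv), MeOH, rt then reflux, 4 h; then 1 M HCl, 0 °C
Reagents that add atoms: none
Why: The malonate anion adds 1,4 to the enone (intermolecular Michael addition) and the methyl-ketone enolate of 3 then closes onto one ester (Claisen/Dieckmann condensation), driven by formation of the stabilised enolate of the cyclic β-diketone; the two ring stereocentres form racemic and are erased in step 2.

**Step 2**
Reactants: 4 methyl 2-hydroxy-4-oxo-6-pentylcyclohex-2-ene-1-carboxylate
Product: 6 methyl 2,4-dihydroxy-6-pentylbenzoate, via bromo dione 5 (not isolated)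
Conditions: Br2 (1.05 equiv), DMF, 0 °C, 1 h; then 80 °C, 12 h
Reagents that add atoms: none
Why: Electrophilic bromination at the doubly activated C-3, then thermal 1,4-dehydrobromination through the enol and tautomerisation (oxidative aromatisation), gives the resorcylate while the methyl ester survives at 80 °C.

**Step 3**
Reactants: 6 methyl 2,4-dihydroxy-6-pentylbenzoate
Product: 7 methyl 2,4-bis(benzyloxy)-6-pentylbenzoate
Conditions: BnBr (2.5 equiv), K2CO3 (3 equiv), DMF, 70 °C, 12 h
Reagents that add atoms: benzyl bromide, BrCc1ccccc1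
Why: Williamson ether synthesis on both phenoxides; heat and excess halide bring the hydrogen-bonded 2-OH to full conversion and the ester is untouched.

**Step 4**
Reactants: 7 methyl 2,4-bis(benzyloxy)-6-pentylbenzoate
Product: 8 2,4-bis(benzyloxy)-6-pentylbenzoic acid
Conditions: KOH (10 equiv), DMSO/H2O 4:1, 95 °C, 8 h; then 2 M HCl, 0 °C
Reagents that add atoms: potassium hydroxide, [K+].[OH-] (oxygen of the new carboxyl OH)
Why: Saponification of the di-ortho-substituted ester needs the poorly solvated hydroxide of aqueous DMSO at 95 °C, conditions to which benzyl ethers are inert.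

**Step 5**
Reactants: 9 (E)-hept-3-en-2-one; 2 dimethyl malonate
Product: 11 methyl 2-hydroxy-4-oxo-6-propylcyclohex-2-ene-1-carboxylate, via Michael adduct 10 (not isolated)
Conditions: NaOMe (1.1 equiv), MeOH, rt then reflux, 4 h; then 1 M HCl, 0 °C
Reagents that add atoms: none
Why: Same intermolecular Michael addition and Claisen/Dieckmann ring closure as in step 1, now on the propyl enone; the racemic ring stereocentres are erased in step 6.

**Step 6**
Reactants: 11 methyl 2-hydroxy-4-oxo-6-propylcyclohex-2-ene-1-carboxylate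
Product: 13 methyl 2,4-dihydroxy-6-propylbenzoate, via bromo dione 12 (not isolated)
Conditions: Br2 (1.05 equiv), DMF, 0 °C, 1 h; then 80 °C, 12 h
Reagents that add atoms: none
Why: Bromination and dehydrobromination (oxidative aromatisation) exactly as in step 2.

**Step 7**
Reactants: 13 methyl 2,4-dihydroxy-6-propylbenzoate
Product: 14 2,4-dihydroxy-6-propylbenzoic acid
Conditions: 2.5 M aq NaOH (10 equiv), MeOH, reflux under N2, 6 h; then cold 2 M HCl to pH 2 at 0 °C, extract, evaporate below 30 °C
Reagents that add atoms: sodium hydroxide, [Na+].[OH-] (oxygen of the new carboxyl OH)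
Why: Saponification; the phenoxide-carboxylate polyanion does not decarboxylate in base, and cold acidification avoids protodecarboxylation of the free β-resorcylic acid.

**Step 8**
Reactants: 14 2,4-dihydroxy-6-propylbenzoic acid
Product: 15 benzyl 2,4-dihydroxy-6-propylbenzoate
Conditions: BnBr (1.05 equiv), KHCO3 (1.2 equiv), DMF, rt, 16 h
Reagents that add atoms: benzyl bromide, BrCc1ccccc1
Why: Hydrogencarbonate deprotonates only the carboxylic acid and not the phenols, so SN2 O-alkylation gives the benzyl ester alone.

**Step 9**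
Reactants: 8 2,4-bis(benzyloxy)-6-pentylbenzoic acid; 15 benzyl 2,4-dihydroxy-6-propylbenzoate
Product: 17 benzyl 4-{[2,4-bis(benzyloxy)-6-pentylbenzoyl]oxy}-2-hydroxy-6-propylbenzoate, via mixed anhydride 16 (not isolated)
Conditions: (CF3CO)2O (4 equiv), toluene, rt, 4 h; aq NaHCO3 work-up
Reagents that add atoms: none
Why: Mixed-anhydride esterification: the acyl trifluoroacetate 16 of the hindered acid acylates the free 4-OH of 15, whereas the 2-OH is hydrogen-bonded to and flanked by the benzyl ester carbonyl; any aryl trifluoroacetate is cleaved in the hydrogencarbonate wash.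

**Step 10**
Reactants: 17 benzyl 4-{[2,4-bis(benzyloxy)-6-pentylbenzoyl]oxy}-2-hydroxy-6-propylbenzoate
Product: 18 4-[(2,4-dihydroxy-6-pentylbenzoyl)oxy]-2-hydroxy-6-propylbenzoic acid
Conditions: H2 (1 atm), 10% Pd/C, EtOAc, rt, 3 h
Reagents that add atoms: none
Why: Catalytic hydrogenolysis cleaves the two benzyl ethers and the benzyl ester under neutral conditions that leave the aryl ester (depside) link and both arenes intact; there is no stereocentre to set.

## Compound list

1 | (E)-non-3-en-2-one | CCCCC/C=C/C(C)=O | starting material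
2 | dimethyl malonate | COC(=O)CC(=O)OC | starting material
3 | dimethyl 2-(2-oxononan-4-yl)propanedioate (racemic) | CCCCCC(CC(C)=O)C(C(=O)OC)C(=O)OC | intermediate
4 | methyl 2-hydroxy-4-oxo-6-pentylcyclohex-2-ene-1-carboxylate (racemic; enol form of the cyclic β-diketo ester) | CCCCCC1CC(=O)C=C(O)C1C(=O)OC | intermediate
5 | methyl 3-bromo-2-hydroxy-4-oxo-6-pentylcyclohex-2-ene-1-carboxylate (racemic) | CCCCCC1CC(=O)C(Br)=C(O)C1C(=O)OC | intermediate
6 | methyl 2,4-dihydroxy-6-pentylbenzoate | CCCCCc1cc(O)cc(O)c1C(=O)OC | intermediate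
7 | methyl 2,4-bis(benzyloxy)-6-pentylbenzoate | CCCCCc1cc(OCc2ccccc2)cc(OCc2ccccc2)c1C(=O)OC | intermediate
8 | 2,4-bis(benzyloxy)-6-pentylbenzoic acid | CCCCCc1cc(OCc2ccccc2)cc(OCc2ccccc2)c1C(=O)O | intermediate
9 | (E)-hept-3-en-2-one | CCC/C=C/C(C)=O | starting material
10 | dimethyl 2-(2-oxoheptan-4-yl)propanedioate (racemic) | CCCC(CC(C)=O)C(C(=O)OC)C(=O)OC | intermediate
11 | methyl 2-hydroxy-4-oxo-6-propylcyclohex-2-ene-1-carboxylate (racemic; enol form) | CCCC1CC(=O)C=C(O)C1C(=O)OC | intermediate
12 | methyl 3-bromo-2-hydroxy-4-oxo-6-propylcyclohex-2-ene-1-carboxylate (racemic) | CCCC1CC(=O)C(Br)=C(O)C1C(=O)OC | intermediate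
13 | methyl 2,4-dihydroxy-6-propylbenzoate | CCCc1cc(O)cc(O)c1C(=O)OC | intermediate
14 | 2,4-dihydroxy-6-propylbenzoic acid | CCCc1cc(O)cc(O)c1C(=O)O | intermediate
15 | benzyl 2,4-dihydroxy-6-propylbenzoate | CCCc1cc(O)cc(O)c1C(=O)OCc1ccccc1 | intermediate
16 | 2,4-bis(benzyloxy)-6-pentylbenzoic trifluoroacetic anhydride | CCCCCc1cc(OCc2ccccc2)cc(OCc2ccccc2)c1C(=O)OC(=O)C(F)(F)F | intermediate
17 | benzyl 4-{[2,4-bis(benzyloxy)-6-pentylbenzoyl]oxy}-2-hydroxy-6-propylbenzoate | CCCCCc1cc(OCc2ccccc2)cc(OCc2ccccc2)c1C(=O)Oc1cc(O)c(C(=O)OCc2ccccc2)c(CCC)c1 | intermediate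
18 | 4-[(2,4-dihydroxy-6-pentylbenzoyl)oxy]-2-hydroxy-6-propylbenzoic acid (achiral) | CCCCCc1cc(O)cc(O)c1C(=O)Oc1cc(O)c(C(=O)O)c(CCC)c1 | target

## Step count and risks

Total steps: 10. Longest linear sequence: 6 (steps 1, 2, 3, 4, 9, 10, or equally 5, 6, 7, 8, 9, 10).

**Risk 1, step 2 (aromatisation; over-bromination of the electron-rich ring or incomplete dehydrobromination).** The fallback sets out from 4 and comes back at 6. Instead of fighting over-bromination, 4 is treated with excess Br2 (3.1 equiv) in AcOH at rt to 50 °C, which aromatises and brominates both free ring positions to give methyl 3,5-dibromo-2,4-dihydroxy-6-pentylbenzoate F1, a crystalline compound. Hydrogenolytic debromination (H2, 10% Pd/C, NaOAc, MeOH, rt) then removes both bromines and returns 6.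

**Risk 2, step 7 (saponification of the hindered salicylate; the free acid 14 can lose CO2 on acidification or concentration).** The fallback sets out from 9 and comes back at 15, so the free acid is never handled. Dibenzyl malonate (O=C(CC(=O)OCc1ccccc1)OCc1ccccc1) is added to 9 with NaH in THF (0 °C then reflux). The Michael adduct dibenzyl 2-(2-oxoheptan-4-yl)propanedioate F2 cyclises in the same flask, with loss of benzyl alcohol, to benzyl 2-hydroxy-4-oxo-6-propylcyclohex-2-ene-1-carboxylate F3. Br2 (1.05 equiv) in DMF at 0 °C, then 70 °C, aromatises F3 through benzyl 3-bromo-2-hydroxy-4-oxo-6-propylcyclohex-2-ene-1-carboxylate F4 directly to 15. DMF buffers the HBr, but the benzyl ester is more labile than the methyl ester, so the temperature is kept at or below 70 °C.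

**Risk 3, step 9 (depside coupling of a di-ortho-substituted acid; slow acylation or competing trifluoroacetylation of the phenol).** The fallback sets out from 8 and comes back at 17. Acid 8 is converted with oxalyl chloride and catalytic DMF in CH2Cl2 (0 °C to rt) into 2,4-bis(benzyloxy)-6-pentylbenzoyl chloride F5, which is freed of volatiles. F5 is added to 15 and K2CO3 in dry acetone at rt; the more acidic, unhindered 4-phenoxide is acylated and gives 17.

## Further compounds

F1 | step 2 | methyl 3,5-dibromo-2,4-dihydroxy-6-pentylbenzoate | CCCCCc1c(Br)c(O)c(Br)c(O)c1C(=O)OC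
F2 | step 7 | dibenzyl 2-(2-oxoheptan-4-yl)propanedioate (racemic) | CCCC(CC(C)=O)C(C(=O)OCc1ccccc1)C(=O)OCc1ccccc1
F3 | step 7 | benzyl 2-hydroxy-4-oxo-6-propylcyclohex-2-ene-1-carboxylate (racemic) | CCCC1CC(=O)C=C(O)C1C(=O)OCc1ccccc1
F4 | step 7 | benzyl 3-bromo-2-hydroxy-4-oxo-6-propylcyclohex-2-ene-1-carboxylate (racemic) | CCCC1CC(=O)C(Br)=C(O)C1C(=O)OCc1ccccc1
F5 | step 9 | 2,4-bis(benzyloxy)-6-pentylbenzoyl chloride | CCCCCc1cc(OCc2ccccc2)cc(OCc2ccccc2)c1C(=O)Cl
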